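The diene is cut at its central C–C single bond (final Stille coupling) into a (Z)-iodoalkenyl epoxycyclohexenetriol, made by dearomatising a cheap terephthalaldehyde, and a stannylvinyl trimethylcyclohexenol. Everything rests on a formal [4+2] assembly of that carbocycle from two acyclic pieces. A tertiary radical, released by photoredox decarboxylation next to the silyloxy carbon, adds to a 2-alkynyl-1-methylvinylphosphonium salt; reduction gives an ylide that closes onto the tethered aldehyde. One operation thus makes the bond from the quaternary C(CH3)2 carbon to the ring CH and the ring C(CH3)=CH double bond. It exploits the gem-dimethyl carbon as a stabilised radical site and the 1,3-spacing of carbinol carbon and alkene CH.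

Key step: step 7

Assumption: the antipodes named for the chiral catalysts in steps 1, 13 and 19 follow the accepted transition-state models. Each catalyst is available in both forms, so the other antipode would be used if the sense proved opposite.

Step 1
Reactants: 1 methyl 3-hydroxy-2,2-dimethylpropanoate; 2 allyl acetate
Product: 4 methyl (3R)-3-hydroxy-2,2-dimethylhex-5-enoate, via methyl 2,2-dimethyl-3-oxopropanoate 3 (not isolated)
Conditions: [Ir(cod)Cl]2 (2.5 mol %), (R)-Cl,MeO-BIPHEP (5 mol %), 4-chloro-3-nitrobenzoic acid (10 mol %), Cs2CO3 (20 mol %), THF, 100 °C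
Reagents that add atoms: none
Why: In this iridium-catalysed transfer-hydrogenative carbonyl allylation (Krische allylation) the neopentyl alcohol is dehydrogenated to the non-enolisable aldehyde 3, which is allylated by the chiral π-allyliridium complex, so the ligand sets the (R) carbinol centre.

Step 2
Reactants: 4 methyl (3R)-3-hydroxy-2,2-dimethylhex-5-enoate
Product: 5 methyl (3R)-3-[(tert-butyldimethylsilyl)oxy]-2,2-dimethylhex-5-enoate
Conditions: TBSOTf, 2,6-lutidine, CH2Cl2, 0 °C
Reagents that add atoms: tert-butyldimethylsilyl triflate, CC(C)(C)[Si](C)(C)OS(=O)(=O)C(F)(F)F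
Why: Silyl ether protection with the triflate overcomes the hindrance of the neopentyl-type carbinol and masks it against β-elimination and proton transfer in the later ylide chemistry.

Step 3
Reactants: 5 methyl (3R)-3-[(tert-butyldimethylsilyl)oxy]-2,2-dimethylhex-5-enoate
Product: 6 (3R)-3-[(tert-butyldimethylsilyl)oxy]-2,2-dimethylhex-5-enoic acid
Conditions: LiOH, THF/MeOH/H2O, 60 °C; then 1 M HCl
Reagents that add atoms: lithium hydroxide, [Li+].[OH-]
Why: Saponification of the hindered α-quaternary ester needs heat but is safe, because the substrate cannot enolise and the O-silyl group blocks a retro-aldol path.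

Step 4
Reactants: 6 (3R)-3-[(tert-butyldimethylsilyl)oxy]-2,2-dimethylhex-5-enoic acid
Product: 8 (3R)-3-[(tert-butyldimethylsilyl)oxy]-2,2-dimethyl-5-oxopentanoic acid, via secondary ozonide 7 (not isolated)
Conditions: O3, CH2Cl2, −78 °C; then Me2S, −78 °C to rt
Reagents that add atoms: ozone, [O-][O+]=O
Why: Ozonolysis with reductive work-up cleaves the only alkene to the aldehyde and leaves the silyl ether, the acid and the stereocentre untouched.

Step 5
Reactants: 9 ethyltriphenylphosphonium bromide; 10 3-(triisopropylsilyl)prop-2-ynal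
Product: 12 [3-hydroxy-5-(triisopropylsilyl)pent-4-yn-2-yl]triphenylphosphonium tetrafluoroborate, via ethylidenetriphenylphosphorane 11 (not isolated)
Conditions: n-BuLi, THF, −78 °C; 10, −78 °C; then HBF4·OEt2, −78 °C to rt
Reagents that add atoms: tetrafluoroboric acid (diethyl ether complex), [H+].F[B-](F)(F)F
Why: This is a Wittig addition stopped at the adduct stage: ylide 11 adds to the ynal at low temperature and protonation before cycloreversion gives the β-hydroxyphosphonium salt as a diastereomer mixture of no consequence.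

Step 6
Reactants: 12 [3-hydroxy-5-(triisopropylsilyl)pent-4-yn-2-yl]triphenylphosphonium tetrafluoroborate
Product: 14 triphenyl[5-(triisopropylsilyl)pent-2-en-4-yn-2-yl]phosphonium tetrafluoroborate (E/Z mixture), via β-acetoxyphosphonium salt 13 (not isolated)
Conditions: Ac2O, Sc(OTf)3 (2 mol %), CH2Cl2, 0 °C; then Et3N, 0 °C
Reagents that add atoms: none
Why: Lewis acid-catalysed O-acetylation avoids the base that would restart the Wittig collapse, and triethylamine then triggers E1cB loss of acetate through the ylide of 13, the β-elimination route classically used for vinylphosphonium salts.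

Step 7
Reactants: 8 (3R)-3-[(tert-butyldimethylsilyl)oxy]-2,2-dimethyl-5-oxopentanoic acid; 14 triphenyl[5-(triisopropylsilyl)pent-2-en-4-yn-2-yl]phosphonium tetrafluoroborate
Product: 17 tert-butyldimethyl{[(1R,5S)-4,6,6-trimethyl-5-[(triisopropylsilyl)ethynyl]cyclohex-3-en-1-yl]oxy}silane, via cesium carboxylate 15 (not isolated), via phosphonium ylide 16 (not isolated)
Conditions: 14 (1.5 equiv), Cs2CO3 (0.55 equiv), 4CzIPN (3 mol %), MeCN (0.02 M), argon, blue LEDs (450 nm), 25 °C
Reagents that add atoms: none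
Why: Proposed new method: the excited photocatalyst oxidises carboxylate 15, CO2 is lost, the nucleophilic tertiary C(CH3)2 radical adds to the CH terminus of the cationic alkene 14 (first bond), the α-phosphonio radical is reduced by the photocatalyst radical anion to the non-stabilised ylide 16, and 16 olefinates the tethered aldehyde with loss of Ph3PO (second bond, the ring C(CH3)=CH alkene). The closest known reaction types are the photoredox conjunctive olefination, in which a carboxylic acid, a vinylphosphonium salt and an aldehyde are joined intermolecularly by the same radical-polar crossover, and the anionic annulation of vinylphosphonium salts by addition and intramolecular Wittig reaction; new are the tether between radical precursor and aldehyde and the trisubstituted, alkynyl-bearing acceptor. The single ring is closed in the Wittig event, a 6-exo-trig attack of the ylide carbon on the aldehyde followed by syn-cycloreversion of a bicyclic oxaphosphetane, which can only give the endocyclic cis alkene and fixes its position. The one new stereocentre, the ring CH, is set in the radical addition under 1,2-induction by the silyloxy carbon: the new bond forms anti to the C–OSi bond, the bulky phosphonio-bearing carbon lies anti to the carbinol carbon and the alkynyl group takes the sector beside the carbinol H, which leads to the cis (1R,5S) isomer. The step needs addition at the alkene CH and not at the alkyne terminus, secured by the triisopropylsilyl cap and by the polarisation through phosphorus, and ring closure before intermolecular olefination or enolisation, secured by high dilution and the six-membered transition state. Both alkene isomers of 14 converge on the same ylide, and the reaction is redox- and proton-neutral, so the β-silyloxy aldehyde meets no external strong base.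

Step 8
Reactants: 17 tert-butyldimethyl{[(1R,5S)-4,6,6-trimethyl-5-[(triisopropylsilyl)ethynyl]cyclohex-3-en-1-yl]oxy}silane
Product: 18 (1R,5S)-5-ethynyl-4,6,6-trimethylcyclohex-3-en-1-ol
Conditions: TBAF (3 equiv), THF, 0 to 40 °C
Reagents that add atoms: none
Why: Fluoride-mediated desilylation removes the alkynyl triisopropylsilyl group and the hindered silyl ether in one operation without touching the ring CH stereocentre.

Step 9
Reactants: 18 (1R,5S)-5-ethynyl-4,6,6-trimethylcyclohex-3-en-1-ol
Product: 19 (1R,5S)-4,6,6-trimethyl-5-[(E)-2-(tributylstannyl)ethenyl]cyclohex-3-en-1-ol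
Conditions: Bu3SnH, PdCl2(PPh3)2 (2 mol %), THF, 0 °C
Reagents that add atoms: tributyltin hydride, CCCC[SnH](CCCC)CCCC
Why: Palladium-catalysed hydrostannation is a syn addition, and the bulky ring carbon next to the alkyne steers tin to the terminal carbon, which gives the (E)-alkenylstannane and tolerates the free hydroxyl.

Step 10
Reactants: 20 2,5-dimethoxyterephthalaldehyde
Product: 21 2-hydroxy-5-methoxyterephthalaldehyde
Conditions: BCl3 (1.0 equiv), CH2Cl2, −78 to 0 °C; then H2O
Reagents that add atoms: none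
Why: In this chelation-assisted aryl methyl ether cleavage BCl3 binds a formyl oxygen and cleaves the methoxy group ortho to it, and one equivalent stops at the monophenol because the two ortho pairs of the symmetric dialdehyde are equivalent.

Step 11
Reactants: 21 2-hydroxy-5-methoxyterephthalaldehyde
Product: 22 2-hydroxy-4-(hydroxymethyl)-5-methoxybenzaldehyde
Conditions: NaOH (1.0 equiv), NaBH4 (0.3 equiv), EtOH/H2O, 0 °C; then 1 M HCl
Reagents that add atoms: none
Why: In this chemoselective borohydride reduction the sodium phenoxide deactivates the ortho formyl group as a vinylogous carboxylate, so only the formyl group meta to the phenoxide oxygen is reduced.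

Step 12
Reactants: 22 2-hydroxy-4-(hydroxymethyl)-5-methoxybenzaldehyde
Product: 23 2-[(tert-butyldimethylsilyl)oxy]-4-{[(tert-butyldimethylsilyl)oxy]methyl}-5-methoxybenzaldehyde
Conditions: TBSCl (2.4 equiv), imidazole, DMF, rt
Reagents that add atoms: tert-butyldimethylsilyl chloride, CC(C)(C)[Si](C)(C)Cl
Why: Double silyl ether protection removes both acidic protons, which would otherwise disturb the zinc catalyst and the iodination of the next two steps.

Step 13
Reactants: 23 2-[(tert-butyldimethylsilyl)oxy]-4-{[(tert-butyldimethylsilyl)oxy]methyl}-5-methoxybenzaldehyde; 24 propyne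
Product: 26 (1S)-1-(2-[(tert-butyldimethylsilyl)oxy]-4-{[(tert-butyldimethylsilyl)oxy]methyl}-5-methoxyphenyl)but-2-yn-1-ol, via methyl(prop-1-ynyl)zinc 25 (not isolated)
Conditions: Me2Zn, (S,S)-ProPhenol (10 mol %), Ph3PO (20 mol %), toluene, 0 °C; then aq. NH4Cl
Reagents that add atoms: none
Why: In this dinuclear zinc-ProPhenol-catalysed asymmetric alkynylation the alkynylzinc 25 is delivered to one face of the aryl aldehyde held in the chiral pocket, which sets the (S) side-chain carbinol centre.

Step 14
Reactants: 26 (1S)-1-(2-[(tert-butyldimethylsilyl)oxy]-4-{[(tert-butyldimethylsilyl)oxy]methyl}-5-methoxyphenyl)but-2-yn-1-ol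
Product: 28 (1S,2Z)-1-(2-[(tert-butyldimethylsilyl)oxy]-4-{[(tert-butyldimethylsilyl)oxy]methyl}-5-methoxyphenyl)-3-iodobut-2-en-1-ol, via cyclic sodium alkenylalanate 27 (not isolated)
Conditions: Red-Al (2.2 equiv), THF, 0 °C to rt; then I2, −78 °C
Reagents that add atoms: iodine, II
Why: Alkoxide-directed trans-hydroalumination of the propargylic alcohol places aluminium on the distal carbon inside a five-membered ring, and iodinolysis with retention gives the (Z)-iodoalkene that later fixes the Z geometry of the trisubstituted diene bond.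

Step 15
Reactants: 28 (1S,2Z)-1-(2-[(tert-butyldimethylsilyl)oxy]-4-{[(tert-butyldimethylsilyl)oxy]methyl}-5-methoxyphenyl)-3-iodobut-2-en-1-ol
Product: 29 5-{[(tert-butyldimethylsilyl)oxy]methyl}-2-[(1S,2Z)-1-hydroxy-3-iodobut-2-en-1-yl]-4-methoxyphenol
Conditions: K2CO3 (0.3 equiv), MeOH, 0 °C
Reagents that add atoms: none
Why: Base-catalysed methanolysis cleaves only the aryl silyl ether, because phenoxide is by far the better leaving group on silicon, and leaves the alkyl silyl ether in place.

Step 16
Reactants: 29 5-{[(tert-butyldimethylsilyl)oxy]methyl}-2-[(1S,2Z)-1-hydroxy-3-iodobut-2-en-1-yl]-4-methoxyphenol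
Product: 30 5-{[(tert-butyldimethylsilyl)oxy]methyl}-2-[(1S,2Z)-1-hydroxy-3-iodobut-2-en-1-yl]-4,4-dimethoxycyclohexa-2,5-dien-1-one
Conditions: PhI(OAc)2, MeOH, 0 °C
Reagents that add atoms: methanol, CO
Why: In this hypervalent iodine oxidative dearomatisation of a 4-methoxyphenol methanol is captured at the methoxy-bearing para carbon, which gives the quinone monoketal and differentiates the two enone arms.

Step 17
Reactants: 30 5-{[(tert-butyldimethylsilyl)oxy]methyl}-2-[(1S,2Z)-1-hydroxy-3-iodobut-2-en-1-yl]-4,4-dimethoxycyclohexa-2,5-dien-1-one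
Product: 31 (1S,6R)-4-{[(tert-butyldimethylsilyl)oxy]methyl}-1-[(1S,2Z)-1-hydroxy-3-iodobut-2-en-1-yl]-5,5-dimethoxy-7-oxabicyclo[4.1.0]hept-3-en-2-one
Conditions: Ph3COOH (1.5 equiv), NaHMDS (2.0 equiv), toluene, −50 °C; then aq. NH4Cl
Reagents that add atoms: trityl hydroperoxide, OOC(c1ccccc1)(c1ccccc1)c1ccccc1
Why: In this hydroxyl-directed nucleophilic (Weitz–Scheffer) epoxidation of a quinone monoketal the sodium alkoxide of the carbinol binds the peroxide anion and delivers it to the unsubstituted β-carbon of the α-substituted enone arm, from the face on which the C–O bond lies when the carbinol H eclipses the ring C=O (A1,2 strain), which sets both epoxide carbons while the β-substituted arm stays untouched.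

Step 18
Reactants: 31 (1S,6R)-4-{[(tert-butyldimethylsilyl)oxy]methyl}-1-[(1S,2Z)-1-hydroxy-3-iodobut-2-en-1-yl]-5,5-dimethoxy-7-oxabicyclo[4.1.0]hept-3-en-2-one
Product: 32 (1S,6R)-4-{[(tert-butyldimethylsilyl)oxy]methyl}-1-[(1S,2Z)-1-hydroxy-3-iodobut-2-en-1-yl]-7-oxabicyclo[4.1.0]hept-3-ene-2,5-dione
Conditions: montmorillonite K10, wet CH2Cl2, rt
Reagents that add atoms: water, O
Why: Mild heterogeneous acid hydrolysis of the dimethyl ketal frees the second carbonyl without opening the epoxide or ionising the allylic carbinol.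

Step 19
Reactants: 32 (1S,6R)-4-{[(tert-butyldimethylsilyl)oxy]methyl}-1-[(1S,2Z)-1-hydroxy-3-iodobut-2-en-1-yl]-7-oxabicyclo[4.1.0]hept-3-ene-2,5-dione
Product: 33 (1S,2S,5R,6S)-4-{[(tert-butyldimethylsilyl)oxy]methyl}-1-[(1S,2Z)-1-hydroxy-3-iodobut-2-en-1-yl]-7-oxabicyclo[4.1.0]hept-3-ene-2,5-diol
Conditions: (R)-Me-CBS (50 mol %), BH3·SMe2 (3.5 equiv), THF, −30 °C; then MeOH
Reagents that add atoms: none
Why: In this double Corey–Bakshi–Shibata reduction both ring carbonyls show the catalyst the same arrangement of large group (quaternary epoxide carbon, or substituted alkene carbon) and small group, so one catalyst antipode delivers hydride to the epoxide face of each, helped at the ketone next to the quaternary carbon by the alkoxyborane of the side-chain carbinol, and both new hydroxyls end up anti to the epoxide.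

Step 20
Reactants: 33 (1S,2S,5R,6S)-4-{[(tert-butyldimethylsilyl)oxy]methyl}-1-[(1S,2Z)-1-hydroxy-3-iodobut-2-en-1-yl]-7-oxabicyclo[4.1.0]hept-3-ene-2,5-diol
Product: 34 (1S,2S,5R,6S)-4-(hydroxymethyl)-1-[(1S,2Z)-1-hydroxy-3-iodobut-2-en-1-yl]-7-oxabicyclo[4.1.0]hept-3-ene-2,5-diol
Conditions: TBAF/AcOH (1:1), THF, 0 °C
Reagents that add atoms: none
Why: Acetic acid-buffered fluoride desilylation frees the primary allylic alcohol without generating the alkoxides that could start a Payne rearrangement of the epoxy alcohols.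

Step 21
Reactants: 19 (1R,5S)-4,6,6-trimethyl-5-[(E)-2-(tributylstannyl)ethenyl]cyclohex-3-en-1-ol; 34 (1S,2S,5R,6S)-4-(hydroxymethyl)-1-[(1S,2Z)-1-hydroxy-3-iodobut-2-en-1-yl]-7-oxabicyclo[4.1.0]hept-3-ene-2,5-diol
Product: 35 (1R,2S,5R,6S)-4-(hydroxymethyl)-1-{(1S,2Z,4E)-1-hydroxy-5-[(1S,5R)-5-hydroxy-2,6,6-trimethylcyclohex-2-en-1-yl]-3-methylpenta-2,4-dien-1-yl}-7-oxabicyclo[4.1.0]hept-3-ene-2,5-diol
Conditions: Pd2(dba)3 (5 mol %), AsPh3 (20 mol %), NMP, rt, dark
Reagents that add atoms: none
Why: The Stille coupling joins the two alkenyl partners with retention of both geometries under neutral conditions that tolerate the epoxide and all five free hydroxyls, and so delivers the (2Z,4E)-diene of the target directly.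

Compound list
1 | methyl 3-hydroxy-2,2-dimethylpropanoate | COC(=O)C(C)(C)CO | starting material
2 | allyl acetate | C=CCOC(C)=O | starting material
3 | methyl 2,2-dimethyl-3-oxopropanoate | COC(=O)C(C)(C)C=O | intermediate
4 | methyl (3R)-3-hydroxy-2,2-dimethylhex-5-enoate | C=CC[C@@H](O)C(C)(C)C(=O)OC | intermediate
5 | methyl (3R)-3-[(tert-butyldimethylsilyl)oxy]-2,2-dimethylhex-5-enoate | C=CC[C@@H](O[Si](C)(C)C(C)(C)C)C(C)(C)C(=O)OC | intermediate
6 | (3R)-3-[(tert-butyldimethylsilyl)oxy]-2,2-dimethylhex-5-enoic acid | C=CC[C@@H](O[Si](C)(C)C(C)(C)C)C(C)(C)C(=O)O | intermediate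
7 | secondary ozonide (1,2,4-trioxolane) of 6 | C1(OCOO1)C[C@@H](O[Si](C)(C)C(C)(C)C)C(C)(C)C(=O)O | intermediate
8 | (3R)-3-[(tert-butyldimethylsilyl)oxy]-2,2-dimethyl-5-oxopentanoic acid | O=CC[C@@H](O[Si](C)(C)C(C)(C)C)C(C)(C)C(=O)O | intermediate
9 | ethyltriphenylphosphonium bromide | CC[P+](c1ccccc1)(c1ccccc1)c1ccccc1.[Br-] | starting material
10 | 3-(triisopropylsilyl)prop-2-ynal | O=CC#C[Si](C(C)C)(C(C)C)C(C)C | starting material
11 | ethylidenetriphenylphosphorane | CC=P(c1ccccc1)(c1ccccc1)c1ccccc1 | intermediate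
12 | [3-hydroxy-5-(triisopropylsilyl)pent-4-yn-2-yl]triphenylphosphonium tetrafluoroborate (diastereomer mixture) | CC(C(O)C#C[Si](C(C)C)(C(C)C)C(C)C)[P+](c1ccccc1)(c1ccccc1)c1ccccc1.F[B-](F)(F)F | intermediate
13 | [3-acetoxy-5-(triisopropylsilyl)pent-4-yn-2-yl]triphenylphosphonium tetrafluoroborate | CC(C(OC(C)=O)C#C[Si](C(C)C)(C(C)C)C(C)C)[P+](c1ccccc1)(c1ccccc1)c1ccccc1.F[B-](F)(F)F | intermediate
14 | triphenyl[5-(triisopropylsilyl)pent-2-en-4-yn-2-yl]phosphonium tetrafluoroborate (E/Z mixture) | CC(=CC#C[Si](C(C)C)(C(C)C)C(C)C)[P+](c1ccccc1)(c1ccccc1)c1ccccc1.F[B-](F)(F)F | intermediate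
15 | cesium (3R)-3-[(tert-butyldimethylsilyl)oxy]-2,2-dimethyl-5-oxopentanoate | O=CC[C@@H](O[Si](C)(C)C(C)(C)C)C(C)(C)C(=O)[O-].[Cs+] | intermediate
16 | aldehyde-tethered phosphonium ylide (adduct of the tertiary radical and 14 after reduction) | O=CC[C@@H](O[Si](C)(C)C(C)(C)C)C(C)(C)[C@@H](C#C[Si](C(C)C)(C(C)C)C(C)C)C(C)=P(c1ccccc1)(c1ccccc1)c1ccccc1 | intermediate
17 | tert-butyldimethyl{[(1R,5S)-4,6,6-trimethyl-5-[(triisopropylsilyl)ethynyl]cyclohex-3-en-1-yl]oxy}silane | CC1=CC[C@@H](O[Si](C)(C)C(C)(C)C)C(C)(C)[C@H]1C#C[Si](C(C)C)(C(C)C)C(C)C | intermediate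
18 | (1R,5S)-5-ethynyl-4,6,6-trimethylcyclohex-3-en-1-ol | CC1=CC[C@@H](O)C(C)(C)[C@H]1C#C | intermediate
19 | (1R,5S)-4,6,6-trimethyl-5-[(E)-2-(tributylstannyl)ethenyl]cyclohex-3-en-1-ol | CC1=CC[C@@H](O)C(C)(C)[C@H]1/C=C/[Sn](CCCC)(CCCC)CCCC | intermediate
20 | 2,5-dimethoxyterephthalaldehyde | COc1cc(C=O)c(OC)cc1C=O | starting material
21 | 2-hydroxy-5-methoxyterephthalaldehyde | COc1cc(C=O)c(O)cc1C=O | intermediate
22 | 2-hydroxy-4-(hydroxymethyl)-5-methoxybenzaldehyde | COc1cc(C=O)c(O)cc1CO | intermediate
23 | 2-[(tert-butyldimethylsilyl)oxy]-4-{[(tert-butyldimethylsilyl)oxy]methyl}-5-methoxybenzaldehyde | COc1cc(C=O)c(O[Si](C)(C)C(C)(C)C)cc1CO[Si](C)(C)C(C)(C)C | intermediate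
24 | propyne | CC#C | starting material
25 | methyl(prop-1-ynyl)zinc | C[Zn]C#CC | intermediate
26 | (1S)-1-(2-[(tert-butyldimethylsilyl)oxy]-4-{[(tert-butyldimethylsilyl)oxy]methyl}-5-methoxyphenyl)but-2-yn-1-ol | CC#C[C@H](O)c1cc(OC)c(CO[Si](C)(C)C(C)(C)C)cc1O[Si](C)(C)C(C)(C)C | intermediate
27 | cyclic sodium alkenylalanate (five-membered O–Al–C ring, two 2-methoxyethoxy ligands on Al) | CC1=C[C@@H](c2cc(OC)c(CO[Si](C)(C)C(C)(C)C)cc2O[Si](C)(C)C(C)(C)C)O[Al-]1(OCCOC)OCCOC.[Na+] | intermediate
28 | (1S,2Z)-1-(2-[(tert-butyldimethylsilyl)oxy]-4-{[(tert-butyldimethylsilyl)oxy]methyl}-5-methoxyphenyl)-3-iodobut-2-en-1-ol | C/C(I)=C/[C@H](O)c1cc(OC)c(CO[Si](C)(C)C(C)(C)C)cc1O[Si](C)(C)C(C)(C)C | intermediate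
29 | 5-{[(tert-butyldimethylsilyl)oxy]methyl}-2-[(1S,2Z)-1-hydroxy-3-iodobut-2-en-1-yl]-4-methoxyphenol | C/C(I)=C/[C@H](O)c1cc(OC)c(CO[Si](C)(C)C(C)(C)C)cc1O | intermediate
30 | 5-{[(tert-butyldimethylsilyl)oxy]methyl}-2-[(1S,2Z)-1-hydroxy-3-iodobut-2-en-1-yl]-4,4-dimethoxycyclohexa-2,5-dien-1-one | C/C(I)=C/[C@H](O)C1=CC(OC)(OC)C(CO[Si](C)(C)C(C)(C)C)=CC1=O | intermediate
31 | (1S,6R)-4-{[(tert-butyldimethylsilyl)oxy]methyl}-1-[(1S,2Z)-1-hydroxy-3-iodobut-2-en-1-yl]-5,5-dimethoxy-7-oxabicyclo[4.1.0]hept-3-en-2-one | C/C(I)=C/[C@H](O)[C@]12O[C@H]1C(OC)(OC)C(CO[Si](C)(C)C(C)(C)C)=CC2=O | intermediate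
32 | (1S,6R)-4-{[(tert-butyldimethylsilyl)oxy]methyl}-1-[(1S,2Z)-1-hydroxy-3-iodobut-2-en-1-yl]-7-oxabicyclo[4.1.0]hept-3-ene-2,5-dione | C/C(I)=C/[C@H](O)[C@]12O[C@H]1C(=O)C(CO[Si](C)(C)C(C)(C)C)=CC2=O | intermediate
33 | (1S,2S,5R,6S)-4-{[(tert-butyldimethylsilyl)oxy]methyl}-1-[(1S,2Z)-1-hydroxy-3-iodobut-2-en-1-yl]-7-oxabicyclo[4.1.0]hept-3-ene-2,5-diol (both ring hydroxyls anti to the epoxide) | C/C(I)=C/[C@H](O)[C@]12O[C@H]1[C@H](O)C(CO[Si](C)(C)C(C)(C)C)=C[C@@H]2O | intermediate
34 | (1S,2S,5R,6S)-4-(hydroxymethyl)-1-[(1S,2Z)-1-hydroxy-3-iodobut-2-en-1-yl]-7-oxabicyclo[4.1.0]hept-3-ene-2,5-diol | C/C(I)=C/[C@H](O)[C@]12O[C@H]1[C@H](O)C(CO)=C[C@@H]2O | intermediate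
35 | (1R,2S,5R,6S)-4-(hydroxymethyl)-1-{(1S,2Z,4E)-1-hydroxy-5-[(1S,5R)-5-hydroxy-2,6,6-trimethylcyclohex-2-en-1-yl]-3-methylpenta-2,4-dien-1-yl}-7-oxabicyclo[4.1.0]hept-3-ene-2,5-diol | CC1=CC[C@@H](O)C(C)(C)[C@H]1/C=C/C(C)=C\[C@H](O)[C@]12O[C@H]1[C@H](O)C(CO)=C[C@@H]2O | target

Total step count: 21. Longest linear sequence: 12 steps (steps 10 to 21).

Steps most likely to fail

Step 7 (Proposed new method). The hindered tertiary radical may add too slowly to the β-substituted acceptor, so that hydrogen abstraction or reversible carboxylate addition to the phosphonium salt takes over. Facial selectivity at the ring CH may also be poor, because the alkynyl group is small. The fallback uses known chemistry and replaces the radical annulation with a cationic ring closure in which the ring alkene carbons are already connected. It sets out from 10 and comes back at 18.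
- Wittig olefination of 10 with the ylide of (6-methylhept-5-en-2-yl)triphenylphosphonium bromide gives, after separation of the alkene isomers, (E)-(4,8-dimethylnona-3,7-dien-1-yn-1-yl)triisopropylsilane F1.
- Shi epoxidation (D-fructose-derived ketone, Oxone) of the more electron-rich isopropylidene alkene gives the (R)-epoxide F2.
- MeAlCl2 in CH2Cl2 at −78 °C triggers an epoxide-initiated cation-olefin cyclisation through a chair with the C–O bond and the alkynyl group equatorial. Proton loss toward the ring CH2 gives the cis cyclohexenol F3.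
- TBAF converts F3 into 18.

Step 17. The peroxide may be delivered from the wrong face if the sodium alkoxide chelates to the ring carbonyl instead of guiding the peroxide, so that the bulky iodoalkenyl group alone decides the face. The fallback switches from substrate direction to reagent control. It sets out from 30 and comes back at 31.
- Acetylation (Ac2O, pyridine, DMAP) gives the O-acetate F4.
- HF·pyridine frees the primary alcohol to give hydroxymethyl dienone F5.
- Tartrate-mediated nucleophilic epoxidation (Ph3COOH, NaHMDS, matched diisopropyl tartrate, toluene, −60 °C), directed by the primary hydroxymethyl group next to the ketal carbon, gives epoxide F6.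
- TBSCl and imidazole give silyl ether F7, and brief K2CO3/MeOH removes the acetate to give 31.

Step 19. At the ketone next to the epoxide CH, hydride may enter anti to the epoxide C–O bond, so that the substrate bias overrides the catalyst and the hydroxyl ends up syn to the epoxide. The fallback sets the two carbinols one at a time and corrects the second by inversion. It sets out from 32 and comes back at 33.
- Evans–Saksena reduction (Me4NBH(OAc)3, MeCN/AcOH, −30 °C), delivered from the side-chain carbinol, reduces only the ketone next to the quaternary carbon and gives hydroxy enone F8.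
- Luche reduction follows the substrate bias and gives the 5-epimeric diol F9.
- Mitsunobu reaction (4-nitrobenzoic acid, PPh3, DIAD, THF, 0 °C) at this least hindered allylic carbinol inverts it to the 4-nitrobenzoate F10.
- K2CO3/MeOH gives 33.

Further compounds
F1 | step 7 | (E)-(4,8-dimethylnona-3,7-dien-1-yn-1-yl)triisopropylsilane | CC(C)=CCC/C(C)=C/C#C[Si](C(C)C)(C(C)C)C(C)C
F2 | step 7 | (E)-{6-[(2R)-3,3-dimethyloxiran-2-yl]-4-methylhex-3-en-1-yn-1-yl}triisopropylsilane | CC1(C)O[C@@H]1CC/C(C)=C/C#C[Si](C(C)C)(C(C)C)C(C)C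
F3 | step 7 | (1R,5S)-4,6,6-trimethyl-5-[(triisopropylsilyl)ethynyl]cyclohex-3-en-1-ol | CC1=CC[C@@H](O)C(C)(C)[C@H]1C#C[Si](C(C)C)(C(C)C)C(C)C
F4 | step 17 | O-acetate of 30 | C/C(I)=C/[C@H](OC(C)=O)C1=CC(OC)(OC)C(CO[Si](C)(C)C(C)(C)C)=CC1=O
F5 | step 17 | O-acetate of 30 with free hydroxymethyl group | C/C(I)=C/[C@H](OC(C)=O)C1=CC(OC)(OC)C(CO)=CC1=O
F6 | step 17 | O-acetate of 31 with free hydroxymethyl group | C/C(I)=C/[C@H](OC(C)=O)[C@]12O[C@H]1C(OC)(OC)C(CO)=CC2=O
F7 | step 17 | O-acetate of 31 | C/C(I)=C/[C@H](OC(C)=O)[C@]12O[C@H]1C(OC)(OC)C(CO[Si](C)(C)C(C)(C)C)=CC2=O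
F8 | step 19 | 2-hydroxy-5-oxo compound (ketone next to the quaternary carbon of 32 reduced, hydroxyl anti to the epoxide) | C/C(I)=C/[C@H](O)[C@]12O[C@H]1C(=O)C(CO[Si](C)(C)C(C)(C)C)=C[C@@H]2O
F9 | step 19 | 5-epimer of 33 (hydroxyl next to the epoxide CH syn to the epoxide) | C/C(I)=C/[C@H](O)[C@]12O[C@H]1[C@@H](O)C(CO[Si](C)(C)C(C)(C)C)=C[C@@H]2O
F10 | step 19 | 5-O-(4-nitrobenzoate) of 33 | C/C(I)=C/[C@H](O)[C@]12O[C@H]1[C@H](OC(=O)c3ccc(cc3)[N+](=O)[O-])C(CO[Si](C)(C)C(C)(C)C)=C[C@@H]2O
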